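## Retrosynthetic overview

1. The eight-membered ring is closed last at the C2=C3 tetrasubstituted olefin by titanium-mediated reductive coupling of a methyl ketone (C2) with a cyclopentanone (C3). Both carbonyl carbons are normally electrophilic and are joined through ketyl intermediates of reversed polarity.
2. The seco-diketone comes from a 2-(hydroxyalkyl)cyclopentenone: cuprate addition sets C6 and kinetic protonation sets C7.
3. The C7–C8 bond comes from a thiolate-triggered Michael–aldol reaction of (R)-4-silyloxycyclopentenone with a decalin keto aldehyde, which also sets C8.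
4. The keto aldehyde comes from a trans-decalone: C9 by sulfonium-ylide epoxidation and Me3Al opening, the side chain by reductive alkylation of an octalone made by a chiral-imine Robinson annulation.
5. Ring order: gem-dimethylcyclohexane (purchased) → second cyclohexane (annulation) → cyclopentane (purchased enone, attached) → eight-membered ring.

Convention (one line): skeleton carbons are numbered along the target SMILES, C1 = olefinic methyl, C2=C3 the ring olefin, C4–C7 the rest of the cyclopentane (C5–OH, C6–CH3), C8 the ring carbinol, C9–C18 the decalin (C9, C12 quaternary; C15 gem-dimethyl), C19–C20 the CH2CH2 bridge; TBS = tert-butyldimethylsilyl.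

## Route

Step 1
Reactants: 1 3,3-dimethylcyclohexan-1-one
Product: 2 2,5,5-trimethylcyclohexan-1-one (racemic)
Conditions: LiN(iPr)2, THF, −78 °C; MeI, −78 → 0 °C
Reagents that add atoms: iodomethane, CI
Why: Kinetic enolate alkylation; deprotonation occurs at the CH2 remote from the gem-dimethyl carbon, and the new stereocentre is erased in step 2.

Step 2
Reactants: 2 2,5,5-trimethylcyclohexan-1-one; 3 (R)-1-phenylethan-1-amine; 4 but-3-en-2-one
Product: 7 (S)-2,5,5-trimethyl-2-(3-oxobutyl)cyclohexan-1-one, via ketimine 5 (not isolated), via Michael-adduct imine 6 (not isolated)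
Conditions: 3, TsOH (cat.), PhMe, reflux (−H2O); then 4, THF, 40 °C; then 20% aq. AcOH, rt
Reagents that add atoms: water, O
Why: Chiral-imine (deracemizing) Michael addition: the more substituted secondary enamine tautomer of 5 adds to 4 through a compact aza-ene-like transition state on the face away from the phenyl group, giving the quaternary C12 in the (S) series (the antipodal amine is known to give the (R) series), and hydrolysis releases the auxiliary.

Step 3
Reactants: 7 (S)-2,5,5-trimethyl-2-(3-oxobutyl)cyclohexan-1-one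
Product: 8 (S)-4a,7,7-trimethyl-4,4a,5,6,7,8-hexahydronaphthalen-2(3H)-one
Conditions: NaOMe (0.2 equiv), MeOH, rt → 60 °C
Reagents that add atoms: none
Why: Intramolecular aldol condensation (second stage of the Robinson annulation); no new stereocentre.

Step 4
Reactants: 8 (S)-octalone; 9 1,3-dichlorobut-2-ene
Product: 11 trans-fused 1-(3-chlorobut-2-en-1-yl)-4a,7,7-trimethyloctahydronaphthalen-2(1H)-one, via lithium enolate 10 (not isolated)
Conditions: Li (2.2 equiv), NH3(l)/THF, H2O (1.0 equiv), −78 °C; NH3 removed; 9, THF, −78 → 0 °C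
Reagents that add atoms: none
Why: Dissolving-metal enone reduction with regiospecific enolate trapping (reductive alkylation): axial protonation at the β-carbon gives the trans-decalin (C17–H anti to the angular methyl), and the allylic chloride alkylates enolate 10 at C18, where the epimerisable substituent ends equatorial.

Step 5
Reactants: 11 trans-decalone
Product: 12 spiro-oxirane at C9 (oxirane CH2 axial, O equatorial)
Conditions: Me3SI, n-BuLi, THF, −10 °C; then 11, −10 → 0 °C
Reagents that add atoms: trimethylsulfonium iodide, C[S+](C)C.[I-]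
Why: Corey–Chaykovsky epoxidation: the unstabilised sulfonium ylide adds irreversibly from the axial direction, so the new C–C bond (future C8) is axial and the oxygen equatorial.

Step 6
Reactants: 12 spiro-oxirane
Product: 13 neopentyl alcohol (C9: CH3 axial, CH2OH equatorial)
Conditions: Me3Al (4 equiv), hexane/CH2Cl2, −78 → 0 °C; aq. work-up
Reagents that add atoms: trimethylaluminium, C[Al](C)C
Why: Organoaluminium alkylative opening of a 2,2-disubstituted oxirane at the tertiary carbon: the Al-activated C–O bond is attacked by methyl with inversion (methyl enters axially, also the preferred direction for a cation-like centre), which turns C8 equatorial and sets C9.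

Step 7
Reactants: 13 neopentyl alcohol
Product: 14 4-[2-(hydroxymethyl)-2,4a,7,7-tetramethyldecahydronaphthalen-1-yl]butan-2-one
Conditions: H2SO4 (90%), 0 °C, 20 min; ice/H2O
Reagents that add atoms: water, O
Why: Wichterle hydrolysis: protonation of the vinyl chloride, capture by water and loss of HCl unmask the C2 methyl ketone without touching a stereocentre.

Step 8
Reactants: 14 hydroxy ketone
Product: 15 2,4a,7,7-tetramethyl-1-(3-oxobutyl)decahydronaphthalene-2-carbaldehyde
Conditions: (n-Pr4N)RuO4 (5 mol %), NMO, 4 Å MS, CH2Cl2, rt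
Reagents that add atoms: none
Why: Ley–Griffith oxidation of the primary alcohol; the α-carbon is quaternary, so the aldehyde cannot epimerise.

Step 9
Reactants: 15 keto aldehyde; 16 (R)-4-[(tert-butyldimethylsilyl)oxy]cyclopent-2-en-1-one
Product: 18 β-hydroxy ketone (aldol adduct), via aluminium enolate 17 (not isolated)
Conditions: Me2AlSPh (from Me3Al, PhSH), 16, CH2Cl2/hexane, −78 °C; then 15, THF, −78 → −40 °C
Reagents that add atoms: thiophenol (as Me2AlSPh), Sc1ccccc1
Why: Thiolate-triggered Michael–aldol reaction (1-acylvinyl anion equivalent): PhS adds to C6 anti to the silyloxy group, and the cyclic (E)-aluminium enolate 17 attacks the aldehyde anti to sulfur through a closed chair transition state with the bulky group equatorial (anti aldol), which gives C8 the (R) configuration of the target; C6 and C7 are reset in steps 10–12.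

Step 10
Reactants: 18 aldol adduct
Product: 20 2-(1-hydroxyalkyl)cyclopent-2-enone, via sulfoxide 19 (not isolated)
Conditions: mCPBA (1.0 equiv), CH2Cl2, −78 °C; then PhMe, 60 °C
Reagents that add atoms: none
Why: Sulfide oxidation followed by thermal syn-elimination of the sulfoxide (the acidic C7–H is syn to sulfur) restores the enone; C8 and C5 are untouched.

Step 11
Reactants: 20 hydroxy enone
Product: 21 bis-silyl ether of 20
Conditions: TBSOTf, 2,6-lutidine, CH2Cl2, −78 → −20 °C
Reagents that add atoms: tert-butyldimethylsilyl trifluoromethanesulfonate, CC(C)(C)[Si](C)(C)OS(=O)(=O)C(F)(F)F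
Why: Silyl-triflate protection of the hindered secondary alcohol blocks retro-aldol and β-elimination pathways in the next two steps; no stereocentre changes.

Step 12
Reactants: 21 bis-silyl enone
Product: 23 cis-2,3-disubstituted cyclopentanone (seco-diketone), via lithium enolate 22 (not isolated)
Conditions: Me2CuLi (from CuI, MeLi), Et2O, −78 °C; methyl salicylate, −78 °C; aq. NH4Cl; used at once
Reagents that add atoms: lithium dimethylcuprate, [Li+].C[Cu-]C
Why: Cuprate conjugate addition anti to the C5 silyloxy group sets C6, and kinetic protonation of enolate 22 by the chelating phenol on the face away from the new methyl sets C7 in the contra-thermodynamic cis arrangement.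

Step 13
Reactants: 23 seco-diketone
Product: 24 bis-TBS ether of the target
Conditions: TiCl3(DME)1.5, Zn–Cu couple, DME, reflux, slow addition (30 h)
Reagents that add atoms: none
Why: Intramolecular McMurry reductive carbonyl coupling: low-valent titanium turns both ketones into ketyls (carbonyl carbons made nucleophilic), which join C2 and C3 to a titanium pinacolate whose deoxygenation gives the tetrasubstituted olefin and closes the eight-membered ring; the ring forces C20 and C7 cis on the olefin and no sp3 centre is formed.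

Step 14
Reactants: 24 bis-TBS ether
Product: 25 CNP0213887.1 (target diol)
Conditions: Bu4NF, THF, 50 °C
Reagents that add atoms: none
Why: Fluoride desilylation of both ethers; basic conditions avoid acid-promoted addition of the hydroxyls to the tetrasubstituted olefin.

## Compound list

1 | 3,3-dimethylcyclohexan-1-one | CC1(C)CCCC(=O)C1 | starting material
2 | 2,5,5-trimethylcyclohexan-1-one (racemic) | CC1CCC(C)(C)CC1=O | intermediate
3 | (R)-1-phenylethan-1-amine | C[C@@H](N)c1ccccc1 | starting material
4 | but-3-en-2-one (methyl vinyl ketone) | CC(=O)C=C | starting material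
5 | N-[(R)-1-phenylethyl] ketimine of 2 (ring C2 epimers) | CC1CCC(C)(C)CC1=N[C@H](C)c1ccccc1 | intermediate (not isolated)
6 | N-[(R)-1-phenylethyl] ketimine of 7 at the ring carbonyl, quaternary carbon (S) | CC(=O)CC[C@]1(C)CCC(C)(C)CC1=N[C@H](C)c1ccccc1 | intermediate (not isolated)
7 | (S)-2,5,5-trimethyl-2-(3-oxobutyl)cyclohexan-1-one | CC(=O)CC[C@]1(C)CCC(C)(C)CC1=O | intermediate
8 | (S)-4a,7,7-trimethyl-4,4a,5,6,7,8-hexahydronaphthalen-2(3H)-one | O=C1CC[C@]2(C)CCC(C)(C)CC2=C1 | intermediate
9 | 1,3-dichlorobut-2-ene (E/Z mixture) | CC(Cl)=CCCl | starting material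
10 | lithium enolate (C1=C2–OLi) of trans-4a,7,7-trimethyloctahydronaphthalen-2(1H)-one, 8a-H anti to 4a-CH3 | [Li]OC1=C[C@@H]2CC(C)(C)CC[C@@]2(C)CC1 | intermediate (not isolated)
11 | trans-fused 1-(3-chlorobut-2-en-1-yl)-4a,7,7-trimethyloctahydronaphthalen-2(1H)-one; side chain equatorial, H-1 anti to H-8a, H-8a anti to 4a-CH3; vinyl chloride E/Z | O=C1CC[C@]2(C)CCC(C)(C)C[C@H]2[C@@H]1CC=C(C)Cl | intermediate
12 | spiro-oxirane at C2 of 11; oxirane CH2 axial (face opposite the 4a-CH3), O equatorial | C1O[C@]12CC[C@]3(C)CCC(C)(C)C[C@H]3[C@@H]2CC=C(C)Cl | intermediate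
13 | [1-(3-chlorobut-2-en-1-yl)-2,4a,7,7-tetramethyldecahydronaphthalen-2-yl]methanol; 2-CH3 axial (anti to 4a-CH3), 2-CH2OH equatorial, trans to the C1 chain | OC[C@@]1(C)CC[C@]2(C)CCC(C)(C)C[C@H]2[C@@H]1CC=C(C)Cl | intermediate
14 | 4-[2-(hydroxymethyl)-2,4a,7,7-tetramethyldecahydronaphthalen-1-yl]butan-2-one (configuration as 13) | OC[C@@]1(C)CC[C@]2(C)CCC(C)(C)C[C@H]2[C@@H]1CCC(C)=O | intermediate
15 | 2,4a,7,7-tetramethyl-1-(3-oxobutyl)decahydronaphthalene-2-carbaldehyde (configuration as 13) | O=C[C@@]1(C)CC[C@]2(C)CCC(C)(C)C[C@H]2[C@@H]1CCC(C)=O | intermediate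
16 | (R)-4-[(tert-butyldimethylsilyl)oxy]cyclopent-2-en-1-one | O=C1C=C[C@H](O[Si](C)(C)C(C)(C)C)C1 | starting material
17 | dimethylaluminium enolate of trans-4-(TBSO)-3-(phenylsulfanyl)cyclopentanone | C[Al](C)OC1=C[C@@H](Sc2ccccc2)[C@H](O[Si](C)(C)C(C)(C)C)C1 | intermediate (not isolated)
18 | 2-[(R)-hydroxy(decalinyl)methyl]-3-(phenylsulfanyl)-4-(TBSO)cyclopentan-1-one; ring 2,3-trans and 3,4-trans; decalinyl = the C2 group of 15 | O=C1C[C@@H](O[Si](C)(C)C(C)(C)C)[C@H](Sc2ccccc2)[C@H]1[C@@H](O)[C@@]3(C)CC[C@]4(C)CCC(C)(C)C[C@H]4[C@@H]3CCC(C)=O | intermediate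
19 | sulfoxide of 18 (sulfur epimers) | O=C1C[C@@H](O[Si](C)(C)C(C)(C)C)[C@H](S(=O)c2ccccc2)[C@H]1[C@@H](O)[C@@]3(C)CC[C@]4(C)CCC(C)(C)C[C@H]4[C@@H]3CCC(C)=O | intermediate (not isolated)
20 | (R)-4-(TBSO)-2-[hydroxy(decalinyl)methyl]cyclopent-2-en-1-one; carbinol carbon arranged in space as in 18 | O=C1C[C@@H](O[Si](C)(C)C(C)(C)C)C=C1[C@@H](O)[C@@]2(C)CC[C@]3(C)CCC(C)(C)C[C@H]3[C@@H]2CCC(C)=O | intermediate
21 | bis-TBS ether of 20 | O=C1C[C@@H](O[Si](C)(C)C(C)(C)C)C=C1[C@@H](O[Si](C)(C)C(C)(C)C)[C@@]2(C)CC[C@]3(C)CCC(C)(C)C[C@H]3[C@@H]2CCC(C)=O | intermediate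
22 | lithium enolate (C3=C7) after methyl addition; C6–CH3 trans to C5–OTBS | [Li]OC1=C([C@@H](O[Si](C)(C)C(C)(C)C)[C@@]2(C)CC[C@]3(C)CCC(C)(C)C[C@H]3[C@@H]2CCC(C)=O)[C@@H](C)[C@H](O[Si](C)(C)C(C)(C)C)C1 | intermediate (not isolated)
23 | 4-(TBSO)-3-methyl-2-[(TBSO)(decalinyl)methyl]cyclopentan-1-one; 2,3-cis, 3,4-trans; methyl ketone side chain intact | O=C1C[C@@H](O[Si](C)(C)C(C)(C)C)[C@H](C)[C@@H]1[C@@H](O[Si](C)(C)C(C)(C)C)[C@@]2(C)CC[C@]3(C)CCC(C)(C)C[C@H]3[C@@H]2CCC(C)=O | intermediate
24 | 5,8-bis-O-TBS ether of the target | C/C1=C2\C[C@@H](O[Si](C)(C)C(C)(C)C)[C@H](C)[C@@H]2[C@@H](O[Si](C)(C)C(C)(C)C)[C@@]2(C)CC[C@]3(C)CCC(C)(C)C[C@H]3[C@@H]2CC1 | intermediate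
25 | CNP0213887.1 | C/C1=C2\C[C@@H](O)[C@H](C)[C@@H]2[C@@H](O)[C@@]2(C)CC[C@]3(C)CCC(C)(C)C[C@H]3[C@@H]2CC1 | target

## Step count and risks

Total steps: 14. Longest linear sequence: 14 (1 → 25); 16 is purchased.

Most likely to fail:

Step 13. The medium-ring McMurry closure must form a tetrasubstituted olefin next to β-silyloxy groups and an epimerisable C7. Fallback, from 23 back to 24: SmI2/HMPA in THF gives, by intramolecular pinacol coupling, the cis-1,2-diol F1. Thiocarbonyldiimidazole and DMAP in hot toluene convert it to the cyclic thionocarbonate F2. Stereospecific Corey–Winter-type deoxygenation with 1,3-dimethyl-2-phenyl-1,3,2-diazaphospholidine at 40–60 °C then delivers 24 under neutral conditions.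

Step 12. Kinetic protonation may give too little of the cis ketone, or the cis ketone may epimerise. Fallback, from 20 back to 23 (bypassing steps 11 and 12): treat 20 with excess Me2CuLi and Me3SiCl to give the bis-trimethylsilyl compound F3 (silyl enol ether plus C8–OSiMe3). Saegusa–Ito dehydrogenation with Pd(OAc)2 in MeCN, then K2CO3/MeOH, gives the tetrasubstituted hydroxy enone F4. Hydroxyl-directed hydrogenation with [Ir(cod)(PCy3)(py)]PF6 and H2 adds both hydrogens from the C8–OH face, giving the cis hydroxy ketone F5. In the reactive conformer C8–H eclipses the C6 methyl to avoid allylic strain, which places the hydroxyl on the face that leads to the target C6/C7 configuration. TBSOTf/2,6-lutidine then gives 23.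

Step 9. The C8 configuration relies on the closed aldol transition state overriding the aldehyde's own facial preference. Fallback, from 16 (with 15) back to 20: I2/pyridine in CH2Cl2 converts 16 into the 2-iodo enone F6. Nozaki–Hiyama–Kishi coupling of F6 with 15 (CrCl2, cat. NiCl2, DMF/THF) in the presence of a chiral sulfonamide ligand places C8 under catalyst control and gives 20 directly.

## Further compounds

F1 | step 13 | cis-2,3-diol from pinacol closure of 23 (C2/C3 configuration not assigned) | CC1(O)C2(O)C[C@@H](O[Si](C)(C)C(C)(C)C)[C@H](C)[C@@H]2[C@@H](O[Si](C)(C)C(C)(C)C)[C@@]2(C)CC[C@]3(C)CCC(C)(C)C[C@H]3[C@@H]2CC1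
F2 | step 13 | cyclic thionocarbonate of F1 | CC12OC(=S)OC23C[C@@H](O[Si](C)(C)C(C)(C)C)[C@H](C)[C@@H]3[C@@H](O[Si](C)(C)C(C)(C)C)[C@@]3(C)CC[C@]4(C)CCC(C)(C)C[C@H]4[C@@H]3CC1
F3 | step 12 | trimethylsilyl enol ether (C3=C7) with C8–OSiMe3, C6–CH3 trans to C5–OTBS | C[Si](C)(C)OC1=C([C@@H](O[Si](C)(C)C)[C@@]2(C)CC[C@]3(C)CCC(C)(C)C[C@H]3[C@@H]2CCC(C)=O)[C@@H](C)[C@H](O[Si](C)(C)C(C)(C)C)C1
F4 | step 12 | 4-(TBSO)-3-methyl-2-[hydroxy(decalinyl)methyl]cyclopent-2-en-1-one | O=C1C[C@@H](O[Si](C)(C)C(C)(C)C)C(C)=C1[C@@H](O)[C@@]2(C)CC[C@]3(C)CCC(C)(C)C[C@H]3[C@@H]2CCC(C)=O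
F5 | step 12 | 2,3-cis-4-(TBSO)-3-methyl-2-[hydroxy(decalinyl)methyl]cyclopentan-1-one | O=C1C[C@@H](O[Si](C)(C)C(C)(C)C)[C@H](C)[C@@H]1[C@@H](O)[C@@]2(C)CC[C@]3(C)CCC(C)(C)C[C@H]3[C@@H]2CCC(C)=O
F6 | step 9 | (R)-4-[(tert-butyldimethylsilyl)oxy]-2-iodocyclopent-2-en-1-one | O=C1C(I)=C[C@H](O[Si](C)(C)C(C)(C)C)C1
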